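Assumption: the target is taken as the free zwitterionic N-oxide (N⁺–O⁻), not as a salt or hydrate.

## Analysis of the target

Target 19 is a gramine N-oxide: a 1-methylindole that carries bromine at C2, C5 and C6 and a CH2–N⁺(CH3)2–O⁻ group at C3. It has no stereocentre, since the oxidised nitrogen bears two identical methyl groups, so nothing has to be controlled in space. The N-oxide is the most fragile group: it is easily reduced and can undergo a Meisenheimer shift on heating, so it must be made last. The C3–CH2–N unit is of the gramine type and ionises to a 3-methyleneindoleninium ion once the nitrogen is quaternised or protonated. The C2–Br bond becomes a vinylogous acyl bromide whenever C3 carries a carbonyl group and is then open to addition–elimination by amines or hydroxide. The three C–Br bonds also rule out palladium-catalysed hydrogenation and lithium–halogen exchange conditions. The real difficulty is the placement of the bromines: electrophilic bromination of an indole does not reliably give the 5,6-pattern, and C2 is not where an electrophile goes once C3 carries an acceptor. The strategy rests on C2, which is bonded to N1, to C3 and to bromine and so has the substitution of an imidoyl bromide carbon. N1–C2(Br) can therefore be brought in as an aryl–N=CBr2 group, C3 as the benzylic carbon of an ortho acetate side chain, and the C5/C6 bromines with the benzene starting material.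

## Retrosynthetic reasoning

**N–O bond.** Target 19 is cut back to tertiary amine 18. The oxygen is added last because no later step could tolerate it. The forward step has to oxidise the only basic nitrogen without touching the indole, which three bromines make a poor partner for a peracid.

**Side-chain C–N bond.** Amine 18 is cut at CH2–N to alcohol 16, by way of its sulfonate 17. This uses the native electrophilicity of an indol-3-ylmethyl carbon. Alcohol 16 comes from ester 15 by hydride reduction. This order is chosen over an amide because no amine nucleophile then meets the molecule while C3 still carries a carbonyl group, when the C2 bromine would be exposed to addition–elimination.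

**N1–CH3 bond.** Ester 15 is cut to the N–H indole 14. The forward step is an alkylation of an acidic acylindole N–H. It is placed directly after the ring closure so that no acidic proton is left for the hydride step.

**C2–C3 bond (key disconnection).** Indole 14 is cut between C2 and C3 to isocyanide dibromide 12; the 3H-indole 13 lies in between. This cut pairs a nucleophilic benzylic ester carbon with an electrophilic imidoyl carbon, and the C2 bromine arrives as part of the electrophile. Ring formation and C2 halogenation become one event and the indole never has to be brominated. The forward step needs carbon attack by the enolate, loss of exactly one bromide, and tautomerisation to the aromatic ring.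

**C–Br bonds at the imidoyl carbon.** Dibromide 12 is cut to isocyanide 10 and bromine 11. The forward step is α-addition of the halogen to the divalent isocyanide carbon. It must be run dry and cold, because 12 is sensitive to hydrolysis.

**Isocyanide nitrogen.** Isocyanide 10 comes from formamide 9 by dehydration. Formamide 9 comes from nitro ester 7 through aniline 8. The forward sequence must keep the aryl bromides through the nitro reduction. It must also formylate 8 before its nitrogen can close onto the neighbouring ester.

**Acetate side chain.** Nitro ester 7 is the methyl ester of acid 6. Acid 6 is cut at the CH2–CO bond to nitrotoluene 2 and diethyl oxalate 3, with keto ester 4 and keto acid 5 in between. The nitro group serves twice: it acidifies the ortho methyl group for acylation and it is the latent indole nitrogen. An oxidative cleavage then removes the surplus carbon.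

**Aryl C–N bond.** Nitrotoluene 2 is cut to 3,4-dibromotoluene 1. Nitration is directed by the methyl group (ortho) and the C3 bromine (para) to the same carbon, which fixes the future C5/C6 bromines relative to nitrogen.

## Alternatives that were turned down

**Alternative 1:** The benzene ring is built onto a pyrrole by cutting C7–C7a and C3a–C4. In the forward step the free α- and β-positions of pyrrole amide A3 attack, under acid, the two masked aldehyde carbons of the dibromosuccinaldehyde equivalent A2. Loss of both alkoxy groups then aromatises the new ring to indole A1.
- For: it is convergent and very short, the two benzenoid bromines arrive in an unambiguous 5,6-relationship, and the C3 substituent is already an amide. On step count it is stronger than the chosen route.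
- Against: the β-carbon of A3 next to the amide is its least nucleophilic position. The oxocarbenium ions from A2 are destabilised by the adjacent bromine and can lose HBr instead of aromatising as planned, which would cost a bromine. Acid also oligomerises pyrroles.
- Against: A1 still lacks the C2 bromine, which would have to be added by metalation in the presence of two aryl bromides.
- Comparison: the chosen strategy is longer, but all three bromines are fixed by construction and the ring closure itself sets C2–Br.

**Alternative 2:** The benzene ring is cut at C4–C5 and C6–C7. In the forward step the pyrone diene of pyranopyrrolone A5 adds the bis-silyl alkyne A6 across C4 and C7. Decarboxylative cycloreversion of the bridged lactone gives the bis-silyl indole A4, whose silyl groups would later be exchanged for bromine.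
- For: the regiochemistry is certain, and the silicon placeholders tolerate metal chemistry that aryl bromides do not.
- Against: A5 needs several steps of its own, and A6 is a hindered, electronically unactivated dienophile that would need forcing temperatures.
- Against: the second ipso-bromodesilylation must occur ortho to a new bromine and competes with protodesilylation. The C2 bromine is again missing from A4.
- Comparison: it is the longest option and postpones two halogenation problems, where the chosen route has none after the nitration of 1.

**Alternative 3:** The pyrrole ring is cut at N1–C2. In the forward step the carbamate nitrogen of the ortho-(2,2-dibromovinyl)anilide A8 displaces one vinylic bromide, under base or copper catalysis, to give the N-Boc 2-bromoindole amide A7.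
- For: closure of ortho-gem-dibromovinyl anilides to 2-bromoindoles is an established reaction type, so on precedent this alternative is stronger than the chosen key step. It also installs C2–Br by ring closure and has C3 already at the amide level.
- Against: A8 is a tetrasubstituted dibromoalkene that must come from dibromo-olefination of the hindered, poorly electrophilic keto amide A9. A9 in turn needs a regiodefined aminoaryl glyoxylate.
- Against: copper catalysis can engage the aryl bromides or the second vinylic bromide. The Boc group has to be exchanged for methyl, and the amide must be reduced next to the activated C2 bromine.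
- Comparison: the chosen strategy gives up precedent. In return it offers a precursor 12 that comes from a nitration/Reissert sequence, a metal-free closure, and an ester that is reduced without exposing C2–Br to amines. The uncertainty is confined to one step that has a known-chemistry fallback.

Key step: step 7

## Route

Step 1
Reactants: 1 3,4-dibromotoluene
Product: 2 4,5-dibromo-2-nitrotoluene
Conditions: fuming HNO3, H2SO4, 0 °C → rt; recrystallisation from EtOH
Reagents that add atoms: nitric acid, O[N+](=O)[O-]
Why: Electrophilic aromatic nitration; the carbon ortho to the methyl group and para to the C3 bromine is activated by both substituents and is unhindered, so this isomer should dominate and crystallise free of minor regioisomers.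

Step 2
Reactants: 2 4,5-dibromo-2-nitrotoluene; 3 diethyl oxalate
Product: 6 2-(4,5-dibromo-2-nitrophenyl)acetic acid, via ethyl 3-(4,5-dibromo-2-nitrophenyl)-2-oxopropanoate 4 (not isolated), via 3-(4,5-dibromo-2-nitrophenyl)-2-oxopropanoic acid 5 (not isolated)
Conditions: KOtBu, Et2O/THF, 0 °C → rt; then aq. NaOH, 30% H2O2, 0–10 °C; then aq. HCl
Reagents that add atoms: hydrogen peroxide, OO
Why: Reissert condensation: the methyl group ortho to the nitro group is deprotonated and acylated by 3, with hindered KOtBu chosen to limit SNAr at the bromine para to the nitro group. Saponification and alkaline H2O2 then cleave keto acid 5 oxidatively, with loss of one carbon, to the arylacetic acid.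

Step 3
Reactants: 6 2-(4,5-dibromo-2-nitrophenyl)acetic acid
Product: 7 methyl 2-(4,5-dibromo-2-nitrophenyl)acetate
Conditions: MeOH, H2SO4 (cat.), reflux
Reagents that add atoms: methanol, CO
Why: Fischer esterification of an unhindered arylacetic acid; the nitro group and the aryl bromides are inert to acid.

Step 4
Reactants: 7 methyl 2-(4,5-dibromo-2-nitrophenyl)acetate
Product: 9 methyl 2-(4,5-dibromo-2-formamidophenyl)acetate, via methyl 2-(2-amino-4,5-dibromophenyl)acetate 8 (not isolated)
Conditions: H2 (1 atm), sulfided Pt/C, EtOAc, rt; filtration through Celite; then HCO2Ac (from HCO2H and Ac2O), 0 °C → rt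
Reagents that add atoms: acetic formic anhydride, CC(=O)OC=O
Why: Catalytic nitro hydrogenation over sulfided platinum, which does not hydrogenolyse aryl C–Br bonds, followed by N-formylation with a mixed anhydride. Aniline 8, made less nucleophilic by the para bromine, should be formylated at 0 °C faster than it can lactamise onto the ester.

Step 5
Reactants: 9 methyl 2-(4,5-dibromo-2-formamidophenyl)acetate
Product: 10 methyl 2-(4,5-dibromo-2-isocyanophenyl)acetate
Conditions: POCl3, Et3N, CH2Cl2, −30 → 0 °C; cold aq. Na2CO3 work-up
Reagents that add atoms: none
Why: Dehydration of an N-aryl formamide to the isocyanide with POCl3 and a tertiary amine; at or below 0 °C Et3N is too weak to deprotonate the benzylic ester, so the isocyanide should not close to an indole prematurely.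

Step 6
Reactants: 10 methyl 2-(4,5-dibromo-2-isocyanophenyl)acetate; 11 bromine
Product: 12 methyl 2-[4,5-dibromo-2-(dibromomethylideneamino)phenyl]acetate
Conditions: Br2 (1.0 equiv), CH2Cl2, −78 → −20 °C, dark, Ar; solvent removed cold, used crude
Reagents that add atoms: none
Why: α-Addition of a halogen to the divalent isocyanide carbon, the classical preparation of isocyanide dihalides; it is fast at low temperature, whereas the deactivated ring and the benzylic CH2 would need a catalyst or radical initiation to react with Br2. The product is moisture-sensitive and is carried on without chromatography.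

Step 7
Reactants: 12 methyl 2-[4,5-dibromo-2-(dibromomethylideneamino)phenyl]acetate
Product: 14 methyl 2,5,6-tribromo-1H-indole-3-carboxylate, via methyl 2,5,6-tribromo-3H-indole-3-carboxylate 13 (not isolated)
Conditions: LiN(SiMe3)2 (2.2 equiv), THF, −78 °C, slow addition of 12 to the base (0.02 M) → 0 °C; then sat. aq. NH4Cl
Reagents that add atoms: none
Why: Proposed new method: the hindered amide base should remove the benzylic proton of 12, which is acidified by the ester and the electron-poor ring, faster than it adds to the imidoyl carbon, and the enolate carbon then attacks the N=CBr2 carbon. Addition to the C=N π* and loss of bromide, or ionisation to an N-aryl bromonitrilium ion followed by 5-endo-dig capture, forms the C2–C3 bond and gives 3H-indole 13; the second equivalent of base removes its C3 proton and the quench delivers the aromatic 1H-indole 14. The pyrrole ring closes in a formal 5-(enolexo)-endo-trig addition–elimination, which should be feasible because rotation about the aryl–N bond places the C=N π* over the enolate p orbital, as in the known 5-endo-trig closures of ortho-substituted β,β-dihalostyrenes to 2-haloindoles. The closest known reactions are the base- or Cu2O-induced closure of ortho-isocyanophenylacetates to indole-3-carboxylates, which joins the same two carbons, and the substitution of isocyanide dihalides by stabilised carbanions. No stereocentre remains, since C3 of 13 becomes planar on tautomerisation. Carbon attack rather than oxygen attack is secured by ring size, because O-attack would need a seven-membered ring. Single substitution is secured by aromatisation, because in the indolide the remaining C2–Br is a vinylogous carbamoyl bromide on an anionic ring and no longer an imidoyl halide. Inverse addition at high dilution is meant to suppress attack of the enolate on a second molecule of 12, and dry THF keeps the dibromide from hydrolysing.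

Step 8
Reactants: 14 methyl 2,5,6-tribromo-1H-indole-3-carboxylate
Product: 15 methyl 2,5,6-tribromo-1-methylindole-3-carboxylate
Conditions: MeI, K2CO3, DMF, rt
Reagents that add atoms: iodomethane, CI
Why: N-Alkylation (SN2) of the acidic N–H of a 3-acylindole; carbonate is too weak a nucleophile to displace the C2 bromine at room temperature.

Step 9
Reactants: 15 methyl 2,5,6-tribromo-1-methylindole-3-carboxylate
Product: 16 (2,5,6-tribromo-1-methylindol-3-yl)methanol
Conditions: iBu2AlH (2.5 equiv), CH2Cl2, −78 → 0 °C; aq. potassium sodium tartrate
Reagents that add atoms: none
Why: Hydride reduction of a vinylogous carbamate ester to the primary alcohol by a Lewis-acidic aluminium hydride that leaves aryl and vinylic C–Br bonds intact; the neutral tartrate work-up avoids acid-induced ionisation of the indol-3-ylmethanol.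

Step 10
Reactants: 16 (2,5,6-tribromo-1-methylindol-3-yl)methanol
Product: 18 1-(2,5,6-tribromo-1-methylindol-3-yl)-N,N-dimethylmethanamine, via (2,5,6-tribromo-1-methylindol-3-yl)methyl methanesulfonate 17 (not isolated)
Conditions: Ms2O, iPr2NEt, CH2Cl2, −40 °C; then Me2NH (2 M in THF, excess), −40 °C → rt
Reagents that add atoms: dimethylamine, CNC; methanesulfonic anhydride, CS(=O)(=O)OS(C)(=O)=O (its atoms remain only in intermediate 17)
Why: Sulfonate activation and amine displacement: the indol-3-ylmethyl mesylate is activated by the indole nitrogen and is captured at the exocyclic carbon by excess secondary amine. C2 is blocked by bromine and, with no carbonyl group left at C3, is no longer prone to addition–elimination.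

Step 11
Reactants: 18 1-(2,5,6-tribromo-1-methylindol-3-yl)-N,N-dimethylmethanamine
Product: 19 1-(2,5,6-tribromo-1-methylindol-3-yl)-N,N-dimethylmethanamine N-oxide
Conditions: mCPBA (1.05 equiv), CH2Cl2, 0 °C; filtration through basic Al2O3 (CH2Cl2/MeOH), no heating
Reagents that add atoms: 3-chloroperoxybenzoic acid, O=C(OO)c1cccc(Cl)c1
Why: Peracid oxidation of a tertiary amine to its N-oxide; the aliphatic nitrogen is the only nucleophilic site, since the indole lone pair is part of the aromatic sextet and the ring is deactivated by three bromines. No β-hydrogen is available for Cope elimination, and cold handling should prevent a Meisenheimer shift.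

## Compound list

1 | 3,4-dibromotoluene | Cc1ccc(Br)c(Br)c1 | starting material
2 | 4,5-dibromo-2-nitrotoluene | Cc1cc(Br)c(Br)cc1[N+](=O)[O-] | intermediate
3 | diethyl oxalate | CCOC(=O)C(=O)OCC | starting material
4 | ethyl 3-(4,5-dibromo-2-nitrophenyl)-2-oxopropanoate (formed as its potassium enolate) | CCOC(=O)C(=O)Cc1cc(Br)c(Br)cc1[N+](=O)[O-] | intermediate (not isolated)
5 | 3-(4,5-dibromo-2-nitrophenyl)-2-oxopropanoic acid (formed as its sodium salt) | OC(=O)C(=O)Cc1cc(Br)c(Br)cc1[N+](=O)[O-] | intermediate (not isolated)
6 | 2-(4,5-dibromo-2-nitrophenyl)acetic acid | OC(=O)Cc1cc(Br)c(Br)cc1[N+](=O)[O-] | intermediate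
7 | methyl 2-(4,5-dibromo-2-nitrophenyl)acetate | COC(=O)Cc1cc(Br)c(Br)cc1[N+](=O)[O-] | intermediate
8 | methyl 2-(2-amino-4,5-dibromophenyl)acetate | COC(=O)Cc1cc(Br)c(Br)cc1N | intermediate (not isolated)
9 | methyl 2-(4,5-dibromo-2-formamidophenyl)acetate | COC(=O)Cc1cc(Br)c(Br)cc1NC=O | intermediate
10 | methyl 2-(4,5-dibromo-2-isocyanophenyl)acetate | COC(=O)Cc1cc(Br)c(Br)cc1[N+]#[C-] | intermediate
11 | bromine | BrBr | starting material
12 | methyl 2-[4,5-dibromo-2-(dibromomethylideneamino)phenyl]acetate | COC(=O)Cc1cc(Br)c(Br)cc1N=C(Br)Br | intermediate
13 | methyl 2,5,6-tribromo-3H-indole-3-carboxylate (racemic, transient) | COC(=O)C1C(Br)=Nc2cc(Br)c(Br)cc21 | intermediate (not isolated)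
14 | methyl 2,5,6-tribromo-1H-indole-3-carboxylate | COC(=O)c1c(Br)[nH]c2cc(Br)c(Br)cc12 | intermediate
15 | methyl 2,5,6-tribromo-1-methylindole-3-carboxylate | COC(=O)c1c(Br)n(C)c2cc(Br)c(Br)cc12 | intermediate
16 | (2,5,6-tribromo-1-methylindol-3-yl)methanol | OCc1c(Br)n(C)c2cc(Br)c(Br)cc12 | intermediate
17 | (2,5,6-tribromo-1-methylindol-3-yl)methyl methanesulfonate | CS(=O)(=O)OCc1c(Br)n(C)c2cc(Br)c(Br)cc12 | intermediate (not isolated)
18 | 1-(2,5,6-tribromo-1-methylindol-3-yl)-N,N-dimethylmethanamine | CN(C)Cc1c(Br)n(C)c2cc(Br)c(Br)cc12 | intermediate
19 | 1-(2,5,6-tribromo-1-methylindol-3-yl)-N,N-dimethylmethanamine N-oxide | Cn1c(Br)c(C[N+](C)(C)[O-])c2cc(Br)c(Br)cc21 | target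

## Step count and least certain steps

Total: 11 steps. Longest linear sequence: 11 steps, from 1 to 19.

**Step 7 (key step, proposed new method).** Several processes could defeat the closure:
- the enolate may attack the N=CBr2 group of a second molecule and oligomerise;
- the amide base may add to the imidoyl carbon;
- adventitious water may hydrolyse the dibromide;
- the endo closure may be too slow to compete with these.

A first change within the approach would be NaH in THF. The fallback uses known chemistry and sets out from isocyanide 10. Cu2O (catalytic) in toluene at 60 °C closes the ortho-isocyanophenylacetate to methyl 5,6-dibromo-1H-indole-3-carboxylate F1. MeI and K2CO3 in DMF give methyl 5,6-dibromo-1-methylindole-3-carboxylate F2. Ester-directed magnesiation at C2 with TMPMgCl·LiCl in THF at −20 °C, then trapping with 1,2-dibromotetrachloroethane, returns to the route at 15.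

**Step 6.** The dibromide may hydrolyse during concentration, or HBr formed from traces of water may decompose it, so that 12 cannot be delivered clean to the key step. The fallback reaches the key-step product through a lactam instead of an N=CBr2 group and sets out from nitro ester 7. C-Acylation with dimethyl carbonate and NaH in THF gives dimethyl 2-(4,5-dibromo-2-nitrophenyl)malonate F3. Fe in AcOH at 80 °C reduces the nitro group with lactamisation to methyl 5,6-dibromo-2-oxoindoline-3-carboxylate F4. POBr3 in 1,2-dichloroethane at 80 °C converts the lactam to the 2-bromoindole and returns to the route at 14.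

**Step 4.** Aniline 8 may lactamise onto the ester before it is formylated, or a C–Br bond may be hydrogenolysed. The fallback accepts the lactamisation, bypasses the isocyanide chemistry and sets out from nitro ester 7. Fe in AcOH at 90 °C gives 5,6-dibromoindolin-2-one F5. Vilsmeier–Haack haloformylation with PBr3 and DMF in refluxing CHCl3 gives 2,5,6-tribromo-1H-indole-3-carbaldehyde F6. MeI and K2CO3 in DMF give 2,5,6-tribromo-1-methylindole-3-carbaldehyde F7. Reductive amination with Me2NH and NaBH(OAc)3 in 1,2-dichloroethane at rt returns to the route at 18.

**Step 10.** Mesylate 17 may ionise to the 3-methyleneindoleninium ion and be captured by unreacted alcohol or by a second indole before the amine is added. The fallback avoids any indol-3-ylmethyl electrophile and sets out from ester 15. AlMe3-mediated aminolysis with Me2NH·HCl in toluene at 80 °C gives 2,5,6-tribromo-N,N,1-trimethylindole-3-carboxamide F8. It is run at the lowest workable temperature to spare the C2 bromine. Reduction with AlH3 (from LiAlH4 and AlCl3) in THF at 0 °C returns to the route at 18.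

**Step 2.** Alkoxide, hydroxide or hydroperoxide may displace the bromine para to the nitro group by SNAr during the condensation or the cleavage. The fallback avoids strong oxygen nucleophiles and sets out from nitrotoluene 2. Leimgruber–Batcho enamine formation with Me2NCH(OMe)2 in DMF at 110 °C gives (E)-2-(4,5-dibromo-2-nitrophenyl)-N,N-dimethylethenamine F9. Hydrolysis with aq. HCl in THF gives 2-(4,5-dibromo-2-nitrophenyl)acetaldehyde F10. Pinnick oxidation (NaClO2, NaH2PO4, 2-methyl-2-butene, tBuOH/H2O) returns to the route at 6.

## Further compounds

F1 | step 7 | methyl 5,6-dibromo-1H-indole-3-carboxylate | COC(=O)c1c[nH]c2cc(Br)c(Br)cc12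
F2 | step 7 | methyl 5,6-dibromo-1-methylindole-3-carboxylate | COC(=O)c1cn(C)c2cc(Br)c(Br)cc12
F3 | step 6 | dimethyl 2-(4,5-dibromo-2-nitrophenyl)malonate | COC(=O)C(C(=O)OC)c1cc(Br)c(Br)cc1[N+](=O)[O-]
F4 | step 6 | methyl 5,6-dibromo-2-oxoindoline-3-carboxylate (racemic, enolisable) | COC(=O)C1C(=O)Nc2cc(Br)c(Br)cc21
F5 | step 4 | 5,6-dibromoindolin-2-one | O=C1Cc2cc(Br)c(Br)cc2N1
F6 | step 4 | 2,5,6-tribromo-1H-indole-3-carbaldehyde | O=Cc1c(Br)[nH]c2cc(Br)c(Br)cc12
F7 | step 4 | 2,5,6-tribromo-1-methylindole-3-carbaldehyde | O=Cc1c(Br)n(C)c2cc(Br)c(Br)cc12
F8 | step 10 | 2,5,6-tribromo-N,N,1-trimethylindole-3-carboxamide | CN(C)C(=O)c1c(Br)n(C)c2cc(Br)c(Br)cc12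
F9 | step 2 | (E)-2-(4,5-dibromo-2-nitrophenyl)-N,N-dimethylethenamine | CN(C)/C=C/c1cc(Br)c(Br)cc1[N+](=O)[O-]
F10 | step 2 | 2-(4,5-dibromo-2-nitrophenyl)acetaldehyde | O=CCc1cc(Br)c(Br)cc1[N+](=O)[O-]
A1 | alternative 1 | 5,6-dibromo-N,N,1-trimethylindole-3-carboxamide | CN(C)C(=O)c1cn(C)c2cc(Br)c(Br)cc12
A2 | alternative 1 | 3,4-dibromo-2,5-dimethoxytetrahydrofuran (mixture of diastereomers) | COC1OC(OC)C(Br)C1Br
A3 | alternative 1 | N,N,1-trimethylpyrrole-3-carboxamide | CN(C)C(=O)c1ccn(C)c1
A4 | alternative 2 | methyl 1-methyl-5,6-bis(trimethylsilyl)indole-3-carboxylate | COC(=O)c1cn(C)c2cc([Si](C)(C)C)c([Si](C)(C)C)cc12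
A5 | alternative 2 | methyl 1-methyl-5-oxo-1,5-dihydropyrano[3,4-b]pyrrole-3-carboxylate | COC(=O)C1=CN(C)C2=COC(=O)C=C12
A6 | alternative 2 | bis(trimethylsilyl)acetylene | C[Si](C)(C)C#C[Si](C)(C)C
A7 | alternative 3 | tert-butyl 2,5,6-tribromo-3-(dimethylcarbamoyl)indole-1-carboxylate | CN(C)C(=O)c1c(Br)n(C(=O)OC(C)(C)C)c2cc(Br)c(Br)cc12
A8 | alternative 3 | tert-butyl N-[4,5-dibromo-2-[1,1-dibromo-3-(dimethylamino)-3-oxoprop-1-en-2-yl]phenyl]carbamate | CN(C)C(=O)C(=C(Br)Br)c1cc(Br)c(Br)cc1NC(=O)OC(C)(C)C
A9 | alternative 3 | tert-butyl N-[4,5-dibromo-2-[2-(dimethylamino)-2-oxoacetyl]phenyl]carbamate | CN(C)C(=O)C(=O)c1cc(Br)c(Br)cc1NC(=O)OC(C)(C)C
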